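## Analysis of the target

Compound **26** is a 5,10-seco-clerodane diacid built on one ten-membered carbocycle, labelled C1H=C2H–C3H=C4(C18O2H)–C5(=C19H2)–C6H2–C7H2–C8H(C17O2H)–C9(C20H3)(C11H2–C12(=O)–3-furyl)–C10H2; these atom labels are kept for every intermediate. Half of the ring is a cross-conjugated triene: C1=C2 is Z, C3=C4 has C2 and C5 cis (E by the sequence rule, because C18 outranks C5), and C5 carries an exocyclic methylene. The other half holds the only two stereocentres, C8 (R, tertiary, α to the C17 carboxyl and so epimerisable) and the neighbouring quaternary C9 (S). On the ring the C20 methyl is cis to C17 and the C11–C12 arm is trans to it. The sensitive parts are the 3-furyl ketone (acids, oxidants, electrophiles), the trienoic acid (6π ring closure, migration of the exocyclic alkene) and the C8 hydrogen. The synthesis is hard because a ten-membered ring must be closed, two ring-cis alkenes must be fixed beside an exocyclic one, and a quaternary centre must be set next to an epimerisable one in a ring with little conformational bias. The strategy rests on the unit C2–C3H=C4(C18)–C5(=C19H2): C5 is a masked ketone, and C3=C4–C18 is a propiolate lying between that ketone carbon and its α-carbon C2. Removing it leaves an eight-membered β-keto ester in which C1–C2 is again a two-carbon insert between C10 and the same ketone carbon, so the ring can be grown from the six-membered ring C5–C6–C7–C8–C9–C10 that already carries C8 and C9.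

## Retrosynthetic reasoning

**26 to 25.** The two carboxylic acids are unmasked last from the methyl esters of **25**, so that no free acid has to pass through the base, palladium and organometallic steps. The forward step must hydrolyse two hindered esters without epimerising C8.

**25 to 20 and 21.** The C12–furyl bond is cut. The furan would not survive the Lewis acids and the methylenation used earlier, so it enters at the end by an acylative cross-coupling of the C12 acid **20** with the furyl unit of **21**. C12 is told apart from C17 and C18 because it is carried as a tert-butyl ester (in **19**), which is removed without hydrolysis.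

**19 to 18.** C5=C19 is cut back to the C5 ketone. The ketone is needed until then as the acceptor and as the anion-stabilising group of the ring-building steps; the forward methylenation must be non-basic.

**18 to 17.** C1=C2 is traced back to a C2 allyl ester. The ester is what makes C2 nucleophilic in the key step; afterwards it is expelled as CO2 while the C1–C2 single bond becomes the alkene.

**17 to 15 and 9 (key disconnection).** C2–C3 and C4–C5 are cut and C2–C5 is restored. This removes the propiolate **9** and contracts the ring to the eight-membered allyl β-keto ester **15**. It is chosen because it turns a medium-ring closure into a ring enlargement, brings C18 at the right oxidation level, and dictates the cis geometry of C3=C4 through a four-membered intermediate. The forward step must make the enolate attack through carbon, close on the ketone and fragment.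

**15 to 13 and 14, then 12 and 11.** These are functional group changes. The allyl ester of **15** comes from the methyl β-keto ester **13** and **14** by an exchange that only a β-keto ester undergoes. The C17 methyl ester of **13** comes from the acyl oxazolidinone **12**. The saturated ring of **12** comes from the unsaturated β-keto ester **11** by hydrogenation. The ring opening that gives **11** leaves the new alkene largely out of conjugation and enolised, so a hydride conjugate reduction is unsafe; hydrogenation is safe, but only while C2 carries a methyl and not an allyl ester.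

**11 to 8 and 9 (via 10).** C10–C1 and C2–C5 are cut and C5–C10 is restored, which gives the six-membered enol silane **8**. The forward [2+2] addition and fragmentation need the enol double bond on the C10 side, next to the quaternary carbon, where deprotonation of a ketone would not place it.

**8 to 5 and 7.** The C9–C11 bond is cut. A Mukaiyama–Michael addition of **7** to enone **5** builds the quaternary centre, leaves the enol silane exactly at C5=C10, and sets C9 relative to C8. The nucleophile enters anti to the C8 acyl group, so the acetate arm ends trans and the methyl cis to C17, as **26** requires. The methyl must therefore already be on the enone and the acetate arm must be the group that is added.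

**5 to 4, then 2 and 3.** The enone is traced to the Diels–Alder adduct **4** of diene **2** and acrylimide **3** (cuts C6–C7 and C8–C9). The auxiliary of **3** fixes the absolute configuration at C8. C8 of **5** is γ to the enone and α to the acyl group and is therefore labile; with the auxiliary still attached, an epimer would be a separable diastereomer and not a loss of enantiopurity. This is why **5** is made as the imide and the auxiliary is kept until **12**.

**2 to 1, and 7 to 6.** Both silyl reagents come from O-silylation of kinetic enolates.

## Alternatives that were turned down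

**Alternative 1:** The C8–C9 bond is cut in a retro-Ireland–Claisen sense, which enlarges the carbocycle to the fourteen-membered allylic lactone A2 (C17 acylating the C12 oxygen, C9=C11 alkene). In the forward step, enolisation and O-silylation of A2 and a [3,3] shift would form C8–C9, contract the ring to ten carbons, free C17 as the acid and leave an (E)-2-(3-furyl)vinyl group on C9, giving A1.
- For it: both stereocentres and the quaternary carbon arise in one pericyclic step with chirality relayed from C12, and the ring forms by contraction. On stereo-economy of the key step it is stronger than the chosen route.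
- Against it: A2 must already contain the whole base-sensitive triene and must be closed by macrolactonisation at a hindered furyl carbinol. The chair or boat preference of a macrocyclic ketene acetal is not secured, so the C8/C9 relationship is uncertain. Afterwards C11=C12 must be hydrated selectively at C12 beside three other alkenes and the furan, and C18 must be oxidised from the silyl ether to the acid on the finished, fragile molecule.
- Comparison: the chosen route sets C8 and C9 in two separate, well-understood steps on a six-membered ring and reaches the ring with C17, C18 and C12 already at the carboxyl level. It needs no late oxidation.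

**Alternative 2:** C3=C4 and C5=C19 are cut together by a retro-enyne metathesis, leading to the acyclic dienyne A4. In the forward step, under ethylene (A7), a ruthenium carbene formed at C3 of the terminal Z-diene would add across the C4≡C5 alkyne in the endo sense, close the ten-membered ring and pass on a methylene to C5, giving A3.
- For it: this is the most convergent plan. The ring, the trisubstituted alkene and the exocyclic methylene come from one catalytic step, and C8, C9 and the furyl ketone are set on an open chain. In step count for the ring-forming event it is as strong as or stronger than the chosen route.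
- Against it: for a ten-membered ring the exo mode and the intermolecular reaction of the alkyne with A7 compete with the endo closure. Initiation at a conjugated diene gives a stabilised, sluggish carbene. Nothing in A4 enforces the cis geometry of C3=C4, and C18 again needs late oxidation next to a furan.
- Comparison: the chosen route is longer, but ring size, regiochemistry and alkene geometry are fixed by the starting ring and a cyclobutene intermediate, not by catalyst preference.

**Alternative 3:** The triene is traced back by a retro-[1,7]-hydrogen shift and a retro-ring-opening that reconnects C5–C10, giving the 5,10-cis-fused clerodane dienoate A6. In the forward step, irradiation would open ring A conrotatorily and warming would move a C19 hydrogen to C10, giving A5, which is compound **19** apart from the C17 ester alkyl group.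
- For it: it mirrors the likely biogenesis, forms no C–C bond, and delivers all three alkenes with their geometry and C18 at the right oxidation level in one operation. On alkene control it is stronger than the chosen route.
- Against it: A6 needs four stereocentres, two of which (C5, C10) are then destroyed, a specific cis ring fusion and a homoannular diene ester, which means a long decalin synthesis. Photostationary mixtures, secondary photoproducts, thermal 6π reclosure and hydrogen shift from C6 instead of C19 make the key step uncertain.
- Comparison: the chosen route builds only the two stereocentres that remain and uses ground-state steps, at the price of a separate dehydrogenation and methylenation.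

Key step: step 10

Remark: **3** is treated as a purchasable reagent (otherwise one N-acylation of (S)-4-benzyloxazolidin-2-one with acryloyl chloride), and **1** is used as the commercial, predominantly E material.

## Route

Step 1
Reactants: 1 (E)-pent-3-en-2-one
Product: 2 (E)-tert-butyldimethyl(penta-1,3-dien-2-yloxy)silane
Conditions: LDA, THF, −78 °C; TBSCl, HMPA, −78 → 0 °C
Reagents that add atoms: tert-butyldimethylsilyl chloride, CC(C)(C)[Si](C)(C)Cl
Why: Kinetic deprotonation of the methyl ketone at the α′-methyl group and O-silylation should give the cross-conjugated 2-silyloxydiene with the E-alkene retained.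

Step 2
Reactants: 2 (E)-tert-butyldimethyl(penta-1,3-dien-2-yloxy)silane; 3 (S)-3-acryloyl-4-benzyloxazolidin-2-one
Product: 4 (S)-4-benzyl-3-{[(1R,2S)-4-[(tert-butyldimethylsilyl)oxy]-2-methylcyclohex-3-en-1-yl]carbonyl}oxazolidin-2-one
Conditions: Et2AlCl (1.4 equiv), CH2Cl2, −78 °C
Reagents that add atoms: none
Why: Auxiliary-controlled Diels–Alder reaction: the Et2AlCl chelate of the s-cis acrylimide should be approached anti to the benzyl group, which sets C8 (R). The 1-methyl and 3-silyloxy groups of the diene both direct C9 to the α-carbon and C6 to the β-carbon. The endo adduct (methyl cis to the acyl group) is expected, but C9 is erased in step 3.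

Step 3
Reactants: 4 the cycloadduct
Product: 5 (S)-4-benzyl-3-{[(R)-2-methyl-4-oxocyclohex-2-en-1-yl]carbonyl}oxazolidin-2-one
Conditions: Pd(OAc)2 (1.1 equiv), MeCN, 23 °C
Reagents that add atoms: none
Why: Saegusa–Ito oxidation (palladation at C10, β-hydride elimination of H9) should give the 3-methyl enone. The auxiliary is kept so that any epimerisation at the now vinylogous C8 would show as a separable diastereomer and not as loss of enantiopurity.

Step 4
Reactants: 6 tert-butyl acetate
Product: 7 [(1-tert-butoxyethenyl)oxy]trimethylsilane
Conditions: LDA, THF, −78 °C; TMSCl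
Reagents that add atoms: chlorotrimethylsilane, C[Si](C)(C)Cl
Why: O-Silylation of the lithium ester enolate gives the ketene silyl acetal.

Step 5
Reactants: 5 the enone imide; 7 the ketene silyl acetal
Product: 8 tert-butyl 2-[(1R,6R)-6-{[(S)-4-benzyl-2-oxooxazolidin-3-yl]carbonyl}-1-methyl-3-[(trimethylsilyl)oxy]cyclohex-2-en-1-yl]acetate
Conditions: Tf2NH (5 mol %), CH2Cl2, −78 °C; Et3N; used crude
Reagents that add atoms: none
Why: Mukaiyama–Michael addition under silyl triflimide catalysis: allylic strain with the C9 methyl holds the C8 acyl group pseudo-axial, so the ketene acetal should attack C9 anti to it. The acetate arm then ends trans and the methyl cis to C17, which sets C9 (as in 3,4-disubstituted cyclohexenones in general). Silyl transfer leaves the enol silane regiospecifically at C5=C10.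

Step 6
Reactants: 8 the enol silane; 9 methyl propiolate
Product: 11 methyl (Z,5R,6R)-5-{[(S)-4-benzyl-2-oxooxazolidin-3-yl]carbonyl}-6-(2-tert-butoxy-2-oxoethyl)-6-methyl-2-oxocyclooct-7-ene-1-carboxylate, via silyloxycyclobutene 10 (not isolated)
Conditions: ZrCl4, CH2Cl2–Et2O, −78 → −40 °C; cold NaHCO3 work-up; then TBAF, THF, −78 → 0 °C; AcOH
Reagents that add atoms: none
Why: Lewis acid-promoted stepwise [2+2] cycloaddition (C10 to the propiolate β-carbon, C5 to the α-carbon) gives the 1-silyloxycyclobutene. Fluoride frees the alkoxide, and strain-driven vinylogous retro-aldol cleavage of C5–C10 enlarges the ring by C1 and C2. The low temperature should spare the tert-butyl ester.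

Step 7
Reactants: 11 the unsaturated β-keto ester (keto, enol and double-bond isomers)
Product: 12 methyl (5R,6S)-5-{[(S)-4-benzyl-2-oxooxazolidin-3-yl]carbonyl}-6-(2-tert-butoxy-2-oxoethyl)-6-methyl-2-oxocyclooctane-1-carboxylate
Conditions: H2 (1 atm), Pd/C, EtOAc, 23 °C
Reagents that add atoms: none
Why: Heterogeneous hydrogenation should saturate the ring alkene in whichever tautomer it sits; this is why C2 carries a methyl and not an allyl ester up to this point.

Step 8
Reactants: 12 the saturated imide
Product: 13 dimethyl (5R,6S)-6-(2-tert-butoxy-2-oxoethyl)-6-methyl-2-oxocyclooctane-1,5-dicarboxylate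
Conditions: MeMgBr, MeOH (gives MeOMgBr), CH2Cl2, 0 °C
Reagents that add atoms: methoxymagnesium bromide, CO[Mg]Br
Why: Magnesium methoxide transesterification of the N-acyl oxazolidinone (exocyclic cleavage) should give the C17 methyl ester and return the auxiliary. The β-keto ester is masked as its magnesium chelate and is already a methyl ester.

Step 9
Reactants: 13 the β-keto methyl ester; 14 allyl alcohol
Product: 15 1-allyl 5-methyl (5R,6S)-6-(2-tert-butoxy-2-oxoethyl)-6-methyl-2-oxocyclooctane-1,5-dicarboxylate
Conditions: DMAP (cat.), toluene, 110 °C, 4 Å molecular sieves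
Reagents that add atoms: none
Why: DMAP-catalysed transesterification is specific to β-keto esters (acylketene pathway), so the C17 methyl and C12 tert-butyl esters should not exchange.

Step 10
Reactants: 15 the eight-membered allyl β-keto ester; 9 methyl propiolate
Product: 17 2-allyl 4,8-dimethyl (3E,8R,9S)-9-(2-tert-butoxy-2-oxoethyl)-9-methyl-5-oxocyclodec-3-ene-2,4,8-tricarboxylate, via sodium cyclobutenoxide 16 (not isolated)
Conditions: NaH (1.05 equiv), THF, 0 °C; then 9 added slowly, −20 → 23 °C; AcOH
Reagents that add atoms: none
Why: The sodium enolate of 15 (C2–H between ketone and ester is the only acidic site that is engaged) adds through C2 to the β-carbon of 9 and forms C2–C3. The ester-stabilised vinyl anion at C4 then closes on the C5 ketone by a 4-exo-trig attack (C4–C5) to the bicyclo[6.2.0] cyclobutenoxide 16. Alkoxide-driven retro-aldol cleavage of the strained C2–C5 bond opens 16 to the ten-membered ring, so that ring arises by enlargement and not by end-to-end cyclisation. The closest known reaction is the base-mediated two-carbon ring enlargement of cyclic β-keto esters with acetylenic esters, together with the related enamine–propiolate enlargement. No lasting stereocentre is created: C2 stays enolisable, C8 and C9 are remote and untouched, and the C3=C4 geometry (C2 and C5 cis) is dictated by the four-membered ring. The step needs C- and not O-alkylation, closure of the vinyl anion before it is protonated, and fragmentation toward C2. A preformed, proton-free sodium enolate, slow addition of 9, the strain of 16 and the double stabilisation of the C2 carbanion by the allyl ester and the new enone ester should secure these.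

Step 11
Reactants: 17 the ten-membered allyl ester (C2 epimers and enol forms)
Product: 18 dimethyl (1Z,3E,8R,9S)-9-(2-tert-butoxy-2-oxoethyl)-9-methyl-5-oxocyclodeca-1,3-diene-4,8-dicarboxylate
Conditions: Pd(OAc)2 (10 mol %), dppe (10 mol %), MeCN, 80 °C
Reagents that add atoms: none
Why: Proposed new method: oxidative addition of zerovalent palladium to the allyl ester and loss of CO2 should give a π-allylpalladium dienolate in which the metal can sit on C2; β-hydride elimination of a C1 hydrogen (the only sp3 β-hydrogens) then forms C1=C2 and the allyl hydride collapses to propene; the closest known reaction is the palladium-catalysed decarboxylation–dehydrogenation of allyl β-keto carboxylates to enones, here extended to a vinylogous (γ-carboxy enone) substrate; the ring is expected to favour the conjugated cis,cis-dienone.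

Step 12
Reactants: 18 the dienone
Product: 19 dimethyl (1Z,3E,8R,9S)-9-(2-tert-butoxy-2-oxoethyl)-9-methyl-5-methylidenecyclodeca-1,3-diene-4,8-dicarboxylate
Conditions: Zn, CH2Br2, TiCl4 (reagent pre-formed in THF), CH2Cl2, 0 → 23 °C
Reagents that add atoms: dibromomethane, BrCBr
Why: Takai–Lombardo methylenation: the non-basic gem-dimetallic reagent should attack the ketone without enolising C6 or touching the esters. If the zinc salts cleave some tert-butyl ester, that only anticipates step 13.

Step 13
Reactants: 19 the triene triester
Product: 20 [(1Z,3E,8R,9S)-4,8-bis(methoxycarbonyl)-9-methyl-5-methylidenecyclodeca-1,3-dien-9-yl]acetic acid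
Conditions: TMSOTf, 2,6-lutidine, CH2Cl2, 0 °C; aqueous work-up (pH 4 buffer)
Reagents that add atoms: none
Why: Silyl triflate-mediated cleavage of the tert-butyl ester (loss of isobutene, silyl ester hydrolysed at work-up) should leave the methyl esters and, under buffered aprotic conditions, the triene untouched.

Step 14
Reactants: 20 the C12 acid; 21 3-bromofuran
Product: 25 dimethyl (1Z,3E,8R,9S)-9-[2-(furan-3-yl)-2-oxoethyl]-9-methyl-5-methylidenecyclodeca-1,3-diene-4,8-dicarboxylate, via 3-furyllithium 22 (not isolated), via 3-furylzinc chloride 23 (not isolated), via acid chloride 24 (not isolated)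
Conditions: 21, n-BuLi, THF, −78 °C, then ZnCl2; separately 20, 1-chloro-N,N,2-trimethylprop-1-en-1-amine, CH2Cl2, 0 °C; combined with Pd(PPh3)4 (5 mol %), THF, 0 → 23 °C
Reagents that add atoms: none
Why: Negishi acylation: the acid chloride is made under neutral conditions with the α-chloroenamine and coupled with 3-furylzinc chloride under zerovalent palladium. Organozinc reagents should not add to the methyl esters or the dienoate, and lithiation at −78 °C avoids scrambling to the 2-furyl isomer.

Step 15
Reactants: 25 the furyl ketone diester
Product: 26 (1Z,3E,8R,9S)-9-[2-(furan-3-yl)-2-oxoethyl]-9-methyl-5-methylidenecyclodeca-1,3-diene-4,8-dicarboxylic acid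
Conditions: Me3SnOH, ClCH2CH2Cl, 80 °C; then dilute aqueous HCl
Reagents that add atoms: trimethyltin hydroxide, C[Sn](C)(C)O
Why: Me3SnOH transfers hydroxide to hindered methyl esters under near-neutral conditions, so C8 (α to C17) should not epimerise and the cross-conjugated triene and the furyl ketone should survive.

## Compound list

1 | (E)-pent-3-en-2-one | CC(=O)/C=C/C | starting material
2 | (E)-tert-butyldimethyl(penta-1,3-dien-2-yloxy)silane | C=C(O[Si](C)(C)C(C)(C)C)/C=C/C | intermediate
3 | (S)-3-acryloyl-4-benzyloxazolidin-2-one | C=CC(=O)N1[C@@H](Cc2ccccc2)COC1=O | starting material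
4 | (S)-4-benzyl-3-{[(1R,2S)-4-[(tert-butyldimethylsilyl)oxy]-2-methylcyclohex-3-en-1-yl]carbonyl}oxazolidin-2-one (methyl cis to acyl) | CC(C)(C)[Si](C)(C)OC=1CC[C@@H](C(=O)N2[C@@H](Cc3ccccc3)COC2=O)[C@@H](C)C1 | intermediate
5 | (S)-4-benzyl-3-{[(R)-2-methyl-4-oxocyclohex-2-en-1-yl]carbonyl}oxazolidin-2-one | O=C1CC[C@@H](C(=O)N2[C@@H](Cc3ccccc3)COC2=O)C(C)=C1 | intermediate
6 | tert-butyl acetate | CC(=O)OC(C)(C)C | starting material
7 | [(1-tert-butoxyethenyl)oxy]trimethylsilane | C=C(OC(C)(C)C)O[Si](C)(C)C | intermediate
8 | tert-butyl 2-[(1R,6R)-6-{[(S)-4-benzyl-2-oxooxazolidin-3-yl]carbonyl}-1-methyl-3-[(trimethylsilyl)oxy]cyclohex-2-en-1-yl]acetate (acetate arm trans, methyl cis to the acyl group) | C[Si](C)(C)OC=1CC[C@@H](C(=O)N2[C@@H](Cc3ccccc3)COC2=O)[C@](C)(CC(=O)OC(C)(C)C)C1 | intermediate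
9 | methyl propiolate | C#CC(=O)OC | starting material
10 | methyl 4-{[(S)-4-benzyl-2-oxooxazolidin-3-yl]carbonyl}-5-(2-tert-butoxy-2-oxoethyl)-5-methyl-1-[(trimethylsilyl)oxy]bicyclo[4.2.0]oct-7-ene-8-carboxylate (cis-fused; C8 R and C9 R in target labels; both bridgehead pairs) | C[Si](C)(C)OC12CC[C@@H](C(=O)N3[C@@H](Cc4ccccc4)COC3=O)[C@](C)(CC(=O)OC(C)(C)C)C1C=C2C(=O)OC | intermediate (not isolated)
11 | methyl (Z,5R,6R)-5-{[(S)-4-benzyl-2-oxooxazolidin-3-yl]carbonyl}-6-(2-tert-butoxy-2-oxoethyl)-6-methyl-2-oxocyclooct-7-ene-1-carboxylate (drawn as the keto form with C10=C1; C2 epimers, enol and conjugated isomer possible) | O=C1CC[C@@H](C(=O)N2[C@@H](Cc3ccccc3)COC2=O)[C@](C)(CC(=O)OC(C)(C)C)/C=C\C1C(=O)OC | intermediate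
12 | methyl (5R,6S)-5-{[(S)-4-benzyl-2-oxooxazolidin-3-yl]carbonyl}-6-(2-tert-butoxy-2-oxoethyl)-6-methyl-2-oxocyclooctane-1-carboxylate (C2 epimers and enol) | O=C1CC[C@@H](C(=O)N2[C@@H](Cc3ccccc3)COC2=O)[C@](C)(CC(=O)OC(C)(C)C)CCC1C(=O)OC | intermediate
13 | dimethyl (5R,6S)-6-(2-tert-butoxy-2-oxoethyl)-6-methyl-2-oxocyclooctane-1,5-dicarboxylate (C2 epimers and enol) | O=C1CC[C@@H](C(=O)OC)[C@](C)(CC(=O)OC(C)(C)C)CCC1C(=O)OC | intermediate
14 | allyl alcohol | C=CCO | starting material
15 | 1-allyl 5-methyl (5R,6S)-6-(2-tert-butoxy-2-oxoethyl)-6-methyl-2-oxocyclooctane-1,5-dicarboxylate (ring C1 is C2 of the target, C2 is C5, C5 is C8, C6 is C9; C2 epimers and enol) | O=C1CC[C@@H](C(=O)OC)[C@](C)(CC(=O)OC(C)(C)C)CCC1C(=O)OCC=C | intermediate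
16 | sodium salt of the bicyclo[6.2.0]dec-9-en-1-ol formed from 15 and 9 (cyclobutene C2–C3=C4–C5, alkoxide on C5, allyl ester on C2, methyl ester on C4; cis-fused) | [Na+].[O-]C12CC[C@@H](C(=O)OC)[C@](C)(CC(=O)OC(C)(C)C)CCC1(C(=O)OCC=C)C=C2C(=O)OC | intermediate (not isolated)
17 | 2-allyl 4,8-dimethyl (3E,8R,9S)-9-(2-tert-butoxy-2-oxoethyl)-9-methyl-5-oxocyclodec-3-ene-2,4,8-tricarboxylate (C2 and C5 cis on C3=C4; C2 epimers and enol forms) | O=C1CC[C@@H](C(=O)OC)[C@](C)(CC(=O)OC(C)(C)C)CCC(C(=O)OCC=C)/C=C\1C(=O)OC | intermediate
18 | dimethyl (1Z,3E,8R,9S)-9-(2-tert-butoxy-2-oxoethyl)-9-methyl-5-oxocyclodeca-1,3-diene-4,8-dicarboxylate | O=C1CC[C@@H](C(=O)OC)[C@](C)(CC(=O)OC(C)(C)C)C/C=C\C=C/1C(=O)OC | intermediate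
19 | dimethyl (1Z,3E,8R,9S)-9-(2-tert-butoxy-2-oxoethyl)-9-methyl-5-methylidenecyclodeca-1,3-diene-4,8-dicarboxylate | C=C1CC[C@@H](C(=O)OC)[C@](C)(CC(=O)OC(C)(C)C)C/C=C\C=C/1C(=O)OC | intermediate
20 | [(1Z,3E,8R,9S)-4,8-bis(methoxycarbonyl)-9-methyl-5-methylidenecyclodeca-1,3-dien-9-yl]acetic acid | C=C1CC[C@@H](C(=O)OC)[C@](C)(CC(=O)O)C/C=C\C=C/1C(=O)OC | intermediate
21 | 3-bromofuran | Brc1ccoc1 | starting material
22 | 3-furyllithium | [Li]c1ccoc1 | intermediate (not isolated)
23 | 3-furylzinc chloride | Cl[Zn]c1ccoc1 | intermediate (not isolated)
24 | acid chloride of 20 | C=C1CC[C@@H](C(=O)OC)[C@](C)(CC(=O)Cl)C/C=C\C=C/1C(=O)OC | intermediate (not isolated)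
25 | dimethyl (1Z,3E,8R,9S)-9-[2-(furan-3-yl)-2-oxoethyl]-9-methyl-5-methylidenecyclodeca-1,3-diene-4,8-dicarboxylate | C=C1CC[C@@H](C(=O)OC)[C@](C)(CC(=O)c2ccoc2)C/C=C\C=C/1C(=O)OC | intermediate
26 | (1Z,3E,8R,9S)-9-[2-(furan-3-yl)-2-oxoethyl]-9-methyl-5-methylidenecyclodeca-1,3-diene-4,8-dicarboxylic acid (CNP0137484.1) | C=C1CC[C@@H](C(=O)O)[C@](C)(CC(=O)c2ccoc2)C/C=C\C=C/1C(=O)O | target

## Step count and risks

Total step count: 15. Longest linear sequence: 14 steps (1 → 26 through steps 1–3 and 5–15; step 4 prepares the side-chain reagent 7).

Steps least certain to work: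

**Step 11 (proposed new method).** The most likely failure is that the soft, doubly stabilised carbanion is allylated by the π-allyl fragment at C2 or C4, or is simply protonated, faster than β-hydride elimination occurs. The new C1=C2 bond may also form trans, and the cis-dienone can equilibrate with its 2H-pyran valence tautomer through an oxa-6π closure. The fallback uses known reactions and runs from **17** back to **18**. Pd(PPh3)4 with morpholine as allyl acceptor removes the allyl group, and the vinylogous β-keto acid loses CO2 to give the enone diester F1. LiHMDS and TBSCl convert F1 by γ-deprotonation into the extended silyl dienol ether F2. Saegusa–Ito oxidation of F2 with Pd(OAc)2 then gives **18**.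

**Step 10 (key step).** The most likely failure is protonation of the vinyl anion before it closes on the ketone, which would stop at the open 2-vinyl β-keto ester. O-alkylation, a second addition of **9**, and loss of the C3=C4 geometry while the delocalised anion persists are further risks. The fallback runs from **15** back to **17**. Condensation with pyrrolidine gives the enamino ester F3. Its neutral thermal [2+2] addition to **9** and ring opening give the ring-enlarged aminodiene F4. Mild aqueous acid then hydrolyses F4 to **17**.

**Step 5.** Addition to the β,β-disubstituted enone may be slow or reversible, and desilylation to the ketone would lose the regiochemical information. Facial selectivity could also erode if the acyl group does not stay pseudo-axial. The fallback runs from **5** back to **8**. The Reformatsky reagent F5 (from tert-butyl bromoacetate and zinc) is added under CuBr·SMe2 catalysis with TMSCl as the trap, which gives **8** directly.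

**Step 6.** Bond formation at C10, next to the quaternary carbon, may be sluggish. Stoichiometric ZrCl4 may cleave the tert-butyl ester or protodesilylate **8**. The fallback runs from **5** and **6** back to **11** and avoids a stoichiometric metal Lewis acid. **6** is converted with LDA and TBSCl into the TBS ketene acetal F6. Mukaiyama–Michael addition of F6 to **5** gives the isolable TBS enol ether F7. A Tf2NH-catalysed [2+2] addition of F7 to **9** gives the cyclobutene F8. TBAF at 23 °C then frees the alkoxide of F8 and opens it to **11**.

**Step 12.** The electron-poor dienone may be reduced or undergo conjugate addition with zinc and low-valent titanium, and the 2H-pyran tautomer lowers the amount of free ketone. The fallback runs from **18** back to **19**. Me3SiCH2MgCl with CeCl3 adds 1,2 to the ketone to give the β-hydroxysilane F9. Mild acid then effects the Peterson elimination of F9 to **19**.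

## Further compounds

F1 | step 11 | dimethyl (3E,8R,9S)-9-(2-tert-butoxy-2-oxoethyl)-9-methyl-5-oxocyclodec-3-ene-4,8-dicarboxylate | O=C1CC[C@@H](C(=O)OC)[C@](C)(CC(=O)OC(C)(C)C)CCC/C=C\1C(=O)OC
F2 | step 11 | tert-butyldimethylsilyl dienol ether of F1 (C5–O–Si, C4=C5 and C2=C3) | CC(C)(C)[Si](C)(C)OC=1CC[C@@H](C(=O)OC)[C@](C)(CC(=O)OC(C)(C)C)CCC=CC1C(=O)OC
F3 | step 10 | pyrrolidine enamino ester of 15 (C5–N, C5=C2) | C1CCN(C1)C=2CC[C@@H](C(=O)OC)[C@](C)(CC(=O)OC(C)(C)C)CCC2C(=O)OCC=C
F4 | step 10 | ten-membered 5-(pyrrolidin-1-yl) diene triester (C4=C5 and C2=C3) | C1CCN(C1)C=2CC[C@@H](C(=O)OC)[C@](C)(CC(=O)OC(C)(C)C)CCC(C(=O)OCC=C)=CC2C(=O)OC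
F5 | step 5 | (2-tert-butoxy-2-oxoethyl)zinc bromide | Br[Zn]CC(=O)OC(C)(C)C
F6 | step 6 | tert-butyl[(1-tert-butoxyethenyl)oxy]dimethylsilane | C=C(OC(C)(C)C)O[Si](C)(C)C(C)(C)C
F7 | step 6 | tert-butyldimethylsilyl analogue of 8 | CC(C)(C)[Si](C)(C)OC=1CC[C@@H](C(=O)N2[C@@H](Cc3ccccc3)COC2=O)[C@](C)(CC(=O)OC(C)(C)C)C1
F8 | step 6 | tert-butyldimethylsilyl analogue of 10 | CC(C)(C)[Si](C)(C)OC12CC[C@@H](C(=O)N3[C@@H](Cc4ccccc4)COC3=O)[C@](C)(CC(=O)OC(C)(C)C)C1C=C2C(=O)OC
F9 | step 12 | dimethyl (1Z,3E,8R,9S)-9-(2-tert-butoxy-2-oxoethyl)-5-hydroxy-9-methyl-5-[(trimethylsilyl)methyl]cyclodeca-1,3-diene-4,8-dicarboxylate (C5 epimers) | C[Si](C)(C)CC1(O)CC[C@@H](C(=O)OC)[C@](C)(CC(=O)OC(C)(C)C)C/C=C\C=C/1C(=O)OC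
A1 | alternative 1 | ten-membered C17 acid with (E)-2-(furan-3-yl)vinyl on C9 and C18 silyl ether | C=C1CC[C@@H](C(=O)O)[C@](C)(/C=C/c2ccoc2)C/C=C\C=C/1CO[Si](C)(C)C(C)(C)C
A2 | alternative 1 | fourteen-membered allylic lactone (C17 ester of the C12 furyl carbinol; C12 configuration and C9=C11 geometry left open) | O=C1CCCC(=C)/C(CO[Si](C)(C)C(C)(C)C)=C\C=C/CC(C)=CC(c2ccoc2)O1
A3 | alternative 2 | ten-membered triene with furyl ketone, C17 ethyl ester and C18 silyl ether | C=C1CC[C@@H](C(=O)OCC)[C@](C)(CC(=O)c2ccoc2)C/C=C\C=C/1CO[Si](C)(C)C(C)(C)C
A4 | alternative 2 | acyclic dienyne with terminal (Z)-diene on C10 and C4≡C5 alkyne | C=C/C=C\C[C@@](C)(CC(=O)c1ccoc1)[C@H](C(=O)OCC)CCC#CCO[Si](C)(C)C(C)(C)C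
A5 | alternative 3 | 5,10-seco-clerodane triene triester | C=C1CC[C@@H](C(=O)OCC)[C@](C)(CC(=O)OC(C)(C)C)C/C=C\C=C/1C(=O)OC
A6 | alternative 3 | 5,10-cis-fused clerodane 1,3-dienoate (C5 and C10 a cis pair, not specified further) | COC(=O)C1=CC=CC2C1(C)CC[C@@H](C(=O)OCC)[C@]2(C)CC(=O)OC(C)(C)C
A7 | alternative 2 | ethylene | C=C
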